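1.5 percentage points is the gap that counts here: flasks closer than that are called alike.

    free catalyst + left-handed substrate ⇌ catalyst intermediate A (K1 = 110 M⁻¹, k1 = 48000 M⁻¹ s⁻¹, Ea1 = 24.0 kJ mol⁻¹, ΔH1 = −37.0 kJ mol⁻¹)
    reagent + catalyst intermediate B → free catalyst + right-handed product (k2 = 770 M⁻¹ s⁻¹, Ea2 = 43.0 kJ mol⁻¹)
    reagent + catalyst intermediate A → free catalyst + left-handed product (k3 = 1700 M⁻¹ s⁻¹, Ea3 = 48.0 kJ mol⁻¹)
    free catalyst + right-handed substrate ⇌ catalyst intermediate B (K4 = 1400 M⁻¹, k4 = 1.3 × 10⁵ M⁻¹ s⁻¹, Ea4 = 37.0 kJ mol⁻¹, ΔH4 = −69.0 kJ mol⁻¹)
    reagent + free catalyst → spent catalyst (k5 = 1.4 M⁻¹ s⁻¹, Ea5 = 63.0 kJ mol⁻¹)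
    (constants at 110 °C)

| flask | left-handed substrate | reagent | free catalyst | right-handed substrate | temperature | time |
|---|---|---|---|---|---|---|
| eta | 2.0 mM | 6.00 mM | 20 µM | 2.0 mM | 110 °C | 5.0 s |
| theta | 2.0 mM | 6.00 mM | 20 µM | 2.0 mM | 125 °C | 5.0 s |

1. the best flask by share of left-handed product in all that became left-handed product or right-handed product; "all alike" if 1.5 percentage points covers them all (eta / theta / all alike)
2. share of left-handed product in all that became left-handed product or right-handed product, eta
3. share of left-handed product in all that became left-handed product or right-handed product, theta

- free catalyst is single-handed; left-handed substrate and right-handed substrate are mirror images of each other, charged as a racemate, each of them at the stated concentration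
- the constants hold at 110 °C; other temperatures follow from the activation energies and enthalpies

*What do you carry into this flask?* A ratio. For each hand I multiply its binding constant by its reagent constant, then divide left by right. In eta that gives 0.173, the selectivity factor s. Reagent and free catalyst cancel out of it.

*Why trust binding as an equilibrium?* In eta, catalyst intermediate B lets go at 92.9 s⁻¹, faster than reagent takes it at 4.62 s⁻¹, so binding keeps up.

*Solve the two ends.* At the start, the share of left-handed product is s/(1+s), which is 14.7 % in eta. With both hands used up it is one half, the charges being equal. To join the ends, I hold s constant: the fraction of left-handed substrate remaining is then the fraction of right-handed substrate remaining, raised to the power s.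

*How far along is the flask at the end?* Let u be the fraction of right-handed substrate used. I take the reagent step on catalyst intermediate B, with that form's starting part of the catalyst held steady. In eta, u comes to 0.161, and the join gives 15.7 %.

*And hotter?* In theta, the binding constants become 71.0 M⁻¹ for the left hand and 619 M⁻¹ for the right, and the reagent constant for catalyst intermediate B becomes 1280 M⁻¹ s⁻¹. The enthalpies and activation energies together give 37.0 kJ mol⁻¹ in favour of the left hand, so s rises to 0.269. With u at 0.200, the join gives 22.5 %. My choice is theta.

The forecast also says theta, with 16.1 % for eta and 22.5 % for theta. Its grounds are that “the right-handed substrate's stronger binding weakens more on heating”. My eta figure is lower than the forecast's.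

The simulation gives 16.1 % for eta and 22.5 % for theta, so theta is the better flask, as the forecast said. At 50.0 s, theta stands at 31.3 %, with right-handed substrate at 8.81 % of both charges together. That is a fraction 0.176 of its own charge, and s for theta on that remainder gives 31.2 %. For the bench, this means the share in theta climbs as right-handed substrate is used, standing higher at 50.0 s than at 22.5 % after the asked time.

Second flask: theta with 2.4 mM of reagent. The temperature is that of theta and s contains no reagent, so s stays as it was, while u, taken in proportion to the reagent, falls to 0.0799, and the join gives 21.7 %. The simulation gives 21.8 %.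

The numbers come from no measurement; the rest is arithmetic.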